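All constants belong to no real substance.

Run the same substrate charge through a tank (epsilon), a tube (gamma) and a closed flask (beta), and read the ring each one delivers.

    substrate + ring → side product (k1 = 0.56 L mol⁻¹ h⁻¹)
    ring → over-reaction product (k2 = 0.0073 h⁻¹)
    2 substrate → open dimer (k3 = 0.59 L mol⁻¹ h⁻¹)
    substrate → ring (k4 = 0.074 h⁻¹)

| flask | substrate | remark | time |
|---|---|---|---|
| epsilon | 0.21 M | a single well-mixed tank run continuously and read at steady state, 5.0 d in it on average |  |
| gamma | 0.21 M | a tube with plug flow, the mixed feed as stated, residence time 5.0 d | 5.0 d |
| beta | 0.21 M | a closed flask charged with all of it at once and left for 5.0 d | 5.0 d |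

- percent here means substrate units held: one open dimer or side product counts as two
- two of one species on the left: rate k times its square, two consumed each time
- the stated concentrations are those of everything mixed, before any reaction; amounts are the same in each set-up
- run time (gamma): 5.0 d

- the set-up with the highest amount of ring at the outlet or at the end, in percent of the substrate put in ("none" if the first two lie within 2 percentage points) (epsilon / gamma / beta / none)
- amount of ring at the outlet or at the end, in percent of the substrate put in, epsilon
- amount of ring at the outlet or at the end, in percent of the substrate put in, gamma
- amount of ring at the outlet or at the end, in percent of the substrate put in, beta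

I count half-lives. With substrate absent, ring falls into over-reaction product with a half-life of 3.96 d, which I call the ring clock. At the charged [substrate], ring closure takes 23.0 % of the substrate used, against dimerisation; this is the starting selectivity, and I set the side product aside. Substrate's half-life by ring closure alone is 0.39 d, shorter than the clock, so in gamma and beta I let ring form early and age through 1.26 clock periods, which leaves a fraction 0.416. That gives 9.58 % for gamma, and beta, with the same equations and time, gives 9.58 %. Epsilon's outflow has mixed ages, with a mean survival of 0.533, so I expect at least 12.3 % there and choose epsilon.

The forecast chooses epsilon, with 21.1 % for epsilon, 12.8 % for gamma and 12.8 % for beta; of the late stretch in gamma and beta it says: “Ring then decays”.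

The simulation gives epsilon, with 21.1 %, 12.8 % and 12.8 %, as the forecast said and above my hand figures.

Gamma is not at rest at 5.00 d: substrate stands at 0 %, but ring still holds 12.8 %. The same flask read at 3.0 d holds 18.1 %, and carrying 12.8 % back 0.506 clock periods gives 18.1 %. Ten times the time adds 11.4 periods. At 50.0 d gamma's open dimer still stands at 52.4 %, ring is at 0 %, and over-reaction product has risen from 16.5 % to 29.2 %.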